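**Retrosynthetic overview** (furofuran numbered as 3,7-dioxabicyclo[3.3.0]octane: bridgeheads C1/C5, aryl-bearing C2/C6, ring oxygens O3/O7, methylenes C4/C8)
1. The aryl–C bond between benzofuran C5 and furofuran C2 is made in the penultimate step by Friedel–Crafts capture of a bicyclic oxocarbenium ion, which is generated in the same flask by closing the O7 ring (C1–C8 bond) of a monocyclic 2,3-dihydrofuran that carries a methoxymethyl ether.
2. Enabling feature: C2 lies between ring oxygen O3 and bridgehead C1, and C8 lies between O7 and C1, so an enol ether C1=C2 attacking an O7=C8H2 oxocarbenium ion leaves the positive charge exactly at C2; benzofuran C5 is para to ring oxygen O1 and is the most nucleophilic arene carbon of the other half.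
3. Dihydrofuran half: Evans syn-aldol (sets C5 and C6), MOM ether (the future C8), auxiliary reduction, alkene cleavage to the lactol (O3 ring), dehydration.
4. Arene half: the cis-2,3-dihydrobenzofuran ring is closed by Rh(II)-catalysed benzylic C–H insertion of an aryl diazoacetate (sets benzofuran C2 and C3).
5. Ring order: dihydrobenzofuran ring, then O3 ring, then O7 ring (key step); a single LiAlH4 operation then converts the ester into CH2OH and frees both phenols.

Key step: step 15

Assumption: Rh2(R-PTTL)4 is taken to deliver the (2S,3R) enantiomer of the cis ester in step 14; should its sense of induction be the opposite, Rh2(S-PTTL)4 is used with nothing else changed.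

**Route**

Step 1
Reactants: 1 syringaldehyde
Product: 2 4-formyl-2,6-dimethoxyphenyl pivalate
Conditions: PivCl, Et3N, DMAP (cat.), CH2Cl2, 0 °C → rt
Reagents that add atoms: pivaloyl chloride, CC(C)(C)C(=O)Cl
Why: DMAP-catalysed O-acylation of the phenol; the pivalate makes the syringyl ring electron-poor enough that it neither ionises at its benzylic carbon nor acts as an arene nucleophile in step 15, and it is removed by hydride in step 16.

Step 2
Reactants: 3 (S)-4-benzyloxazolidin-2-one; 4 pent-4-enoyl chloride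
Product: 5 (S)-4-benzyl-3-(pent-4-enoyl)oxazolidin-2-one
Conditions: n-BuLi, THF, −78 °C; then 4, −78 → 0 °C
Reagents that add atoms: none
Why: N-acylation of the lithiated oxazolidinone with an acid chloride, the standard entry to Evans imides.

Step 3
Reactants: 5 (S)-4-benzyl-3-(pent-4-enoyl)oxazolidin-2-one; 2 4-formyl-2,6-dimethoxyphenyl pivalate
Product: 6 (S)-4-benzyl-3-[(2S,3S)-2-allyl-3-(3,5-dimethoxy-4-pivaloyloxyphenyl)-3-hydroxypropanoyl]oxazolidin-2-one
Conditions: Bu2BOTf, i-Pr2NEt, CH2Cl2, −78 → 0 °C; then 2, −78 → 0 °C; pH 7 buffer, MeOH, H2O2, 0 °C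
Reagents that add atoms: none
Why: Evans syn-aldol reaction through the Z-boron enolate and a chair Zimmerman–Traxler transition state, in which the benzyl group of the auxiliary shields one enolate face, so the (2S,3S) syn adduct should form; these two centres become furofuran C5 and C6 with the aryl group exo.

Step 4
Reactants: 6 syn-aldol adduct
Product: 7 (S)-4-benzyl-3-[(2S,3S)-2-allyl-3-(3,5-dimethoxy-4-pivaloyloxyphenyl)-3-(methoxymethoxy)propanoyl]oxazolidin-2-one
Conditions: MOMCl, i-Pr2NEt, Bu4NI (cat.), CH2Cl2, 0 → 40 °C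
Reagents that add atoms: chloromethyl methyl ether, COCCl
Why: Standard MOM ether formation on a secondary alcohol under non-enolising amine conditions; the O–CH2–OMe carbon placed on O7 is the latent C8 of the furofuran.

Step 5
Reactants: 7 MOM-protected aldol imide
Product: 8 (R)-2-[(S)-(3,5-dimethoxy-4-pivaloyloxyphenyl)(methoxymethoxy)methyl]pent-4-en-1-ol
Conditions: NaBH4, THF/H2O (4:1), 0 °C → rt
Reagents that add atoms: none
Why: Borohydride reduction of the N-acyl oxazolidinone at the exocyclic carbonyl releases the auxiliary and gives the primary alcohol without touching the stereocentres, the alkene or the hindered 2,6-dimethoxyaryl pivalate.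

Step 6
Reactants: 8 homoallylic primary alcohol
Product: 9 (4R)-4-[(S)-(3,5-dimethoxy-4-pivaloyloxyphenyl)(methoxymethoxy)methyl]tetrahydrofuran-2-ol (anomer mixture)
Conditions: OsO4 (2 mol%), NaIO4, 2,6-lutidine, dioxane/H2O (3:1), rt
Reagents that add atoms: osmium tetroxide (cat.), O=[Os](=O)(=O)=O; sodium periodate, [Na+].[O-]I(=O)(=O)=O
Why: Lemieux–Johnson cleavage of the terminal alkene gives a γ-hydroxy aldehyde that should close spontaneously to the five-membered lactol, which is the furofuran ring containing O3; the MOM acetal and the arene are not exposed to ozone.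

Step 7
Reactants: 9 lactol
Product: 10 (R)-3-[(S)-(3,5-dimethoxy-4-pivaloyloxyphenyl)(methoxymethoxy)methyl]-2,3-dihydrofuran
Conditions: MsCl, Et3N (5 equiv), CH2Cl2, −20 → 40 °C; chromatography on Et3N-deactivated silica
Reagents that add atoms: none
Why: Dehydration of a lactol through its anomeric mesylate/chloride and amine-induced elimination, the usual route from 2-deoxy lactols to furanoid enol ethers; elimination can only occur towards the ring CH2, giving the C1=C2 enol ether.

Step 8
Reactants: 11 vanillin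
Product: 12 4-formyl-2-methoxyphenyl pivalate
Conditions: PivCl, Et3N, DMAP (cat.), CH2Cl2, 0 °C → rt
Reagents that add atoms: pivaloyl chloride, CC(C)(C)C(=O)Cl
Why: Phenol acylation as in step 1; the pivalate keeps the guaiacyl ring electron-poor so that the benzylic C–O bond of the later cis-dihydrobenzofuran does not ionise under Lewis acid.

Step 9
Reactants: 12 4-formyl-2-methoxyphenyl pivalate
Product: 13 4-(hydroxymethyl)-2-methoxyphenyl pivalate
Conditions: NaBH4, THF/MeOH, 0 °C
Reagents that add atoms: none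
Why: Chemoselective borohydride reduction of an aryl aldehyde, much faster than attack on the hindered aryl pivalate at 0 °C.

Step 10
Reactants: 13 4-(hydroxymethyl)-2-methoxyphenyl pivalate; 14 2-allyl-6-methoxyphenol (o-eugenol)
Product: 15 4-[(2-allyl-6-methoxyphenoxy)methyl]-2-methoxyphenyl pivalate
Conditions: PPh3, DIAD, THF, 0 °C → rt
Reagents that add atoms: none
Why: Mitsunobu etherification of a phenol with a primary benzylic alcohol under neutral conditions that leave the pivalate intact.

Step 11
Reactants: 15 allyl arene benzyl ether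
Product: 17 2-[3-methoxy-2-(3-methoxy-4-pivaloyloxybenzyloxy)phenyl]acetic acid, via arylacetaldehyde 16 (not isolated)
Conditions: O3, CH2Cl2, −78 °C (indicator dye end point); PPh3, −78 °C → rt; crude aldehyde then NaClO2, NaH2PO4, 2-methylbut-2-ene, t-BuOH/H2O, 0 °C → rt
Reagents that add atoms: ozone, [O-][O+]=O; sodium chlorite, [Na+].[O-]Cl=O
Why: Ozonolysis of the terminal alkene is much faster than attack on the arenes at −78 °C, and the sensitive arylacetaldehyde is telescoped into a Pinnick oxidation, which is neutral enough for the pivalate and the benzyl ether.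

Step 12
Reactants: 17 arylacetic acid
Product: 18 methyl 2-[3-methoxy-2-(3-methoxy-4-pivaloyloxybenzyloxy)phenyl]acetate
Conditions: MeI, KHCO3, DMF, rt
Reagents that add atoms: iodomethane, CI
Why: SN2 O-methylation of the carboxylate under weakly basic conditions that do not cleave the aryl pivalate.

Step 13
Reactants: 18 methyl arylacetate
Product: 19 methyl 2-diazo-2-[3-methoxy-2-(3-methoxy-4-pivaloyloxybenzyloxy)phenyl]acetate
Conditions: p-ABSA, DBU, MeCN, 0 °C → rt
Reagents that add atoms: 4-acetamidobenzenesulfonyl azide, CC(=O)Nc1ccc(cc1)S(=O)(=O)N=[N+]=[N-]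
Why: Regitz diazo transfer to the acidic benzylic methylene of an arylacetate, the standard preparation of aryl diazoacetates.

Step 14
Reactants: 19 aryl diazoacetate
Product: 20 methyl (2S,3R)-7-methoxy-2-(3-methoxy-4-pivaloyloxyphenyl)-2,3-dihydrobenzofuran-3-carboxylate (2,3-cis)
Conditions: Rh2(R-PTTL)4 (1 mol%), toluene, −60 °C
Reagents that add atoms: none
Why: Intramolecular 1,5 C–H insertion of the donor/acceptor rhodium carbenoid into the ether-activated benzylic C–H closes the dihydrobenzofuran ring; the concerted insertion transition state gives the 2,3-cis ester as the kinetic product and the chiral carboxylate ligands select one enantiotopic benzylic hydrogen, setting C2 (S) and C3 (R) together.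

Step 15
Reactants: 10 dihydrofuran MOM ether; 20 cis-dihydrobenzofuran ester (1.5 equiv)
Product: 23 methyl (2S,3R)-5-[(1S,3aR,4S,6aR)-4-(3,5-dimethoxy-4-pivaloyloxyphenyl)tetrahydro-1H,3H-furo[3,4-c]furan-1-yl]-7-methoxy-2-(3-methoxy-4-pivaloyloxyphenyl)-2,3-dihydrobenzofuran-3-carboxylate, via methylene oxocarbenium triflate 21 (not isolated), via bicyclic oxocarbenium triflate 22 (not isolated)
Conditions: TMSOTf (1.2 equiv), 2,6-di-tert-butyl-4-methylpyridine (1.5 equiv), 4 Å MS, CH2Cl2, −78 → −30 °C, slow addition of 10 to 20/TMSOTf; Et3N quench at −30 °C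
Reagents that add atoms: none
Why: Proposed new method: TMSOTf should abstract the unhindered methoxy group of the MOM ether to give the O7=C8H2 oxocarbenium ion 21, whose carbon is attacked by enol-ether carbon C1 to close the second tetrahydrofuran ring and leave the bicyclic O3=C2 oxocarbenium ion 22, which is captured at C2 by C5 of arene 20 in a Friedel–Crafts substitution; the closest known reaction types are the Lewis acid-mediated cyclisation of acetals onto 2,3-dihydrofurans to furofuran acetals and the acid-mediated C-arylation of furofuran lactol derivatives (C-aryl glycoside formation), which have not been run in tandem. The ring closure is a cationic five-membered (Prins-type) closure, endo-trig at the oxocarbenium C8=O7 and exo at the enol ether C1=C2, and only the cis ring fusion is accessible, so C1 is fixed by the existing centre C5. The new centre C2 is set by attack of the arene on the convex face of the cis-fused cation, anti to the C8 bridge, which places the aryl group exo as the target requires. Chemoselectivity requires that the cation meets the arene and not unreacted enol ether, which slow addition of 10 to an excess of 20 should secure. Regioselectivity requires attack through C5 of 20, which is para to ring oxygen O1, whereas C4 is shielded by the C3 ester and both pivaloylated rings are deactivated. The pivalates, the low temperature and the hindered pyridine base should also keep the benzylic C–O bonds (benzofuran C2–O1, furofuran C6–O7 and the new C2–O3) from ionising, so neither the cis-dihydrobenzofuran nor the exo aryl groups should epimerise.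

Step 16
Reactants: 23 protected coupling product
Product: 24 4-[(1S,3aR,4S,6aR)-4-[(2S,3S)-2-(4-hydroxy-3-methoxyphenyl)-3-(hydroxymethyl)-7-methoxy-2,3-dihydrobenzofuran-5-yl]tetrahydro-1H,3H-furo[3,4-c]furan-1-yl]-2,6-dimethoxyphenol (target, CNP0126146.1)
Conditions: LiAlH4 (excess), THF, −20 °C → rt; Rochelle salt work-up
Reagents that add atoms: none
Why: Hydride reduction of the methyl ester to the primary alcohol and reductive cleavage of both aryl pivalates in one operation; ester reduction at −20 °C should outrun enolisation so the cis C3 centre is kept (its descriptor changes from R to S only by priority), and no hydrogenolysis or acid is used, so the benzylic ethers survive.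

**Compound list**
1 | syringaldehyde | COc1cc(C=O)cc(OC)c1O | starting material
2 | 4-formyl-2,6-dimethoxyphenyl pivalate | COc1cc(C=O)cc(OC)c1OC(=O)C(C)(C)C | intermediate
3 | (S)-4-benzyloxazolidin-2-one | O=C1N[C@@H](Cc2ccccc2)CO1 | starting material
4 | pent-4-enoyl chloride | C=CCCC(=O)Cl | starting material
5 | (S)-4-benzyl-3-(pent-4-enoyl)oxazolidin-2-one | C=CCCC(=O)N1[C@@H](Cc2ccccc2)COC1=O | intermediate
6 | (S)-4-benzyl-3-[(2S,3S)-2-allyl-3-(3,5-dimethoxy-4-pivaloyloxyphenyl)-3-hydroxypropanoyl]oxazolidin-2-one | O[C@@H]([C@H](CC=C)C(=O)N1[C@@H](Cc2ccccc2)COC1=O)c1cc(OC)c(OC(=O)C(C)(C)C)c(OC)c1 | intermediate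
7 | (S)-4-benzyl-3-[(2S,3S)-2-allyl-3-(3,5-dimethoxy-4-pivaloyloxyphenyl)-3-(methoxymethoxy)propanoyl]oxazolidin-2-one | COCO[C@@H]([C@H](CC=C)C(=O)N1[C@@H](Cc2ccccc2)COC1=O)c1cc(OC)c(OC(=O)C(C)(C)C)c(OC)c1 | intermediate
8 | (R)-2-[(S)-(3,5-dimethoxy-4-pivaloyloxyphenyl)(methoxymethoxy)methyl]pent-4-en-1-ol | COCO[C@@H]([C@H](CC=C)CO)c1cc(OC)c(OC(=O)C(C)(C)C)c(OC)c1 | intermediate
9 | (4R)-4-[(S)-(3,5-dimethoxy-4-pivaloyloxyphenyl)(methoxymethoxy)methyl]tetrahydrofuran-2-ol (anomer mixture) | COCO[C@@H]([C@H]1COC(O)C1)c1cc(OC)c(OC(=O)C(C)(C)C)c(OC)c1 | intermediate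
10 | (R)-3-[(S)-(3,5-dimethoxy-4-pivaloyloxyphenyl)(methoxymethoxy)methyl]-2,3-dihydrofuran | COCO[C@@H]([C@H]1COC=C1)c1cc(OC)c(OC(=O)C(C)(C)C)c(OC)c1 | intermediate
11 | vanillin | COc1cc(C=O)ccc1O | starting material
12 | 4-formyl-2-methoxyphenyl pivalate | COc1cc(C=O)ccc1OC(=O)C(C)(C)C | intermediate
13 | 4-(hydroxymethyl)-2-methoxyphenyl pivalate | COc1cc(CO)ccc1OC(=O)C(C)(C)C | intermediate
14 | 2-allyl-6-methoxyphenol (o-eugenol) | COc1cccc(CC=C)c1O | starting material
15 | 4-[(2-allyl-6-methoxyphenoxy)methyl]-2-methoxyphenyl pivalate | COc1cccc(CC=C)c1OCc1ccc(OC(=O)C(C)(C)C)c(OC)c1 | intermediate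
16 | 2-[3-methoxy-2-(3-methoxy-4-pivaloyloxybenzyloxy)phenyl]acetaldehyde | COc1cccc(CC=O)c1OCc1ccc(OC(=O)C(C)(C)C)c(OC)c1 | intermediate
17 | 2-[3-methoxy-2-(3-methoxy-4-pivaloyloxybenzyloxy)phenyl]acetic acid | COc1cccc(CC(=O)O)c1OCc1ccc(OC(=O)C(C)(C)C)c(OC)c1 | intermediate
18 | methyl 2-[3-methoxy-2-(3-methoxy-4-pivaloyloxybenzyloxy)phenyl]acetate | COC(=O)Cc1cccc(OC)c1OCc1ccc(OC(=O)C(C)(C)C)c(OC)c1 | intermediate
19 | methyl 2-diazo-2-[3-methoxy-2-(3-methoxy-4-pivaloyloxybenzyloxy)phenyl]acetate | COC(=O)C(=[N+]=[N-])c1cccc(OC)c1OCc1ccc(OC(=O)C(C)(C)C)c(OC)c1 | intermediate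
20 | methyl (2S,3R)-7-methoxy-2-(3-methoxy-4-pivaloyloxyphenyl)-2,3-dihydrobenzofuran-3-carboxylate (cis) | COc1cc([C@H]2Oc3c(OC)cccc3[C@H]2C(=O)OC)ccc1OC(=O)C(C)(C)C | intermediate
21 | [(S)-[(R)-2,3-dihydrofuran-3-yl](3,5-dimethoxy-4-pivaloyloxyphenyl)methyl](methylene)oxonium triflate | C=[O+][C@@H]([C@H]1COC=C1)c1cc(OC)c(OC(=O)C(C)(C)C)c(OC)c1.[O-]S(=O)(=O)C(F)(F)F | intermediate
22 | (1R,5R,6S)-6-(3,5-dimethoxy-4-pivaloyloxyphenyl)-3,7-dioxabicyclo[3.3.0]oct-2-en-3-ium triflate | C1=[O+]C[C@H]2[C@@H]1CO[C@@H]2c1cc(OC)c(OC(=O)C(C)(C)C)c(OC)c1.[O-]S(=O)(=O)C(F)(F)F | intermediate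
23 | methyl (2S,3R)-5-[(1S,3aR,4S,6aR)-4-(3,5-dimethoxy-4-pivaloyloxyphenyl)tetrahydro-1H,3H-furo[3,4-c]furan-1-yl]-7-methoxy-2-(3-methoxy-4-pivaloyloxyphenyl)-2,3-dihydrobenzofuran-3-carboxylate | COc1cc([C@H]2Oc3c(OC)cc([C@H]4OC[C@H]5[C@@H]4CO[C@@H]5c4cc(OC)c(OC(=O)C(C)(C)C)c(OC)c4)cc3[C@H]2C(=O)OC)ccc1OC(=O)C(C)(C)C | intermediate
24 | 4-[(1S,3aR,4S,6aR)-4-[(2S,3S)-2-(4-hydroxy-3-methoxyphenyl)-3-(hydroxymethyl)-7-methoxy-2,3-dihydrobenzofuran-5-yl]tetrahydro-1H,3H-furo[3,4-c]furan-1-yl]-2,6-dimethoxyphenol | COc1cc([C@H]2Oc3c(OC)cc([C@H]4OC[C@H]5[C@@H]4CO[C@@H]5c4cc(OC)c(O)c(OC)c4)cc3[C@H]2CO)ccc1O | target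

**Step count and risks**
Total steps: 16. Longest linear sequence: 9 (steps 8–14, 15, 16).

Steps most likely to fail:

1. Step 15 (proposed new method). The bicyclic cation may be consumed by unreacted enol ether (oligomerisation) before the moderately nucleophilic arene reacts, or the arene may attack through a position other than C5. The fallback sets out from 10 and 20 and comes back at 23, using known reaction types only. Compound 10 would be isomerised with catalytic TMSOTf (CH2Cl2, −40 °C; acetal/dihydrofuran cyclisation with return of methoxide) to the isolated bicyclic methyl acetal (1R,5R,6S)-6-(3,5-dimethoxy-4-pivaloyloxyphenyl)-2-methoxy-3,7-dioxabicyclo[3.3.0]octane F1. Arene 20 would be brominated para to O1 (NBS, MeCN, 0 °C) to the 5-bromide F2, borylated (B2pin2, Pd(dppf)Cl2, KOAc, dioxane, 80 °C) to the pinacol boronate F3, and converted with KHF2 (MeOH/H2O) into the potassium aryltrifluoroborate F4. BF3·OEt2-promoted ipso-substitution of F4 by the oxocarbenium ion from F1 (MeCN/CH2Cl2, −40 → 0 °C), again from the convex face, should give 23 with the position of attack fixed by boron.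

2. Step 14. The pivaloyloxy-substituted benzylic C–H is less hydridic than in simple benzyl ethers, and the flanking 3-methoxy group crowds the ether, so enantioselectivity or cis selectivity of the carbenoid insertion may be insufficient. The fallback sets out from 19 and comes back at 20. Diazo ester 19 would be decomposed with achiral Rh2(OAc)4 (CH2Cl2, rt) to the racemic cis ester, that is 20 together with its enantiomer methyl (2R,3S)-7-methoxy-2-(3-methoxy-4-pivaloyloxyphenyl)-2,3-dihydrobenzofuran-3-carboxylate F5. Any trans isomer would be removed by chromatography, and 20 separated from F5 by preparative chiral SFC, so that the absolute configuration comes from resolution instead of catalyst control.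

3. Step 7. The elimination may stall at the anomeric chloride, or the acid-sensitive enol ether may hydrate or oligomerise during elimination and isolation. The fallback sets out from 9 and comes back at 10. Lactol 9 would be converted under neutral conditions (PhSSPh, Bu3P, CH2Cl2, rt) into the phenylthio acetal (4R)-4-[(S)-(3,5-dimethoxy-4-pivaloyloxyphenyl)(methoxymethoxy)methyl]-2-(phenylthio)tetrahydrofuran F6. Oxidation with mCPBA (CH2Cl2, −78 °C) would give the sulfoxide F7, and thermolysis (toluene, NaHCO3, 110 °C) would give 10 by syn-elimination, which can only occur towards the ring CH2.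

**Further compounds**
F1 | step 15 | (1R,5R,6S)-6-(3,5-dimethoxy-4-pivaloyloxyphenyl)-2-methoxy-3,7-dioxabicyclo[3.3.0]octane (anomer mixture) | COC1OC[C@H]2[C@@H]1CO[C@@H]2c1cc(OC)c(OC(=O)C(C)(C)C)c(OC)c1
F2 | step 15 | methyl (2S,3R)-5-bromo-7-methoxy-2-(3-methoxy-4-pivaloyloxyphenyl)-2,3-dihydrobenzofuran-3-carboxylate | COc1cc([C@H]2Oc3c(OC)cc(Br)cc3[C@H]2C(=O)OC)ccc1OC(=O)C(C)(C)C
F3 | step 15 | methyl (2S,3R)-7-methoxy-2-(3-methoxy-4-pivaloyloxyphenyl)-5-(4,4,5,5-tetramethyl-1,3,2-dioxaborolan-2-yl)-2,3-dihydrobenzofuran-3-carboxylate | COc1cc([C@H]2Oc3c(OC)cc(B4OC(C)(C)C(C)(C)O4)cc3[C@H]2C(=O)OC)ccc1OC(=O)C(C)(C)C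
F4 | step 15 | potassium [(2S,3R)-7-methoxy-3-(methoxycarbonyl)-2-(3-methoxy-4-pivaloyloxyphenyl)-2,3-dihydrobenzofuran-5-yl]trifluoroborate | COc1cc([C@H]2Oc3c(OC)cc([B-](F)(F)F)cc3[C@H]2C(=O)OC)ccc1OC(=O)C(C)(C)C.[K+]
F5 | step 14 | methyl (2R,3S)-7-methoxy-2-(3-methoxy-4-pivaloyloxyphenyl)-2,3-dihydrobenzofuran-3-carboxylate (enantiomer of 20) | COc1cc([C@@H]2Oc3c(OC)cccc3[C@@H]2C(=O)OC)ccc1OC(=O)C(C)(C)C
F6 | step 7 | (4R)-4-[(S)-(3,5-dimethoxy-4-pivaloyloxyphenyl)(methoxymethoxy)methyl]-2-(phenylthio)tetrahydrofuran | COCO[C@@H]([C@H]1COC(Sc2ccccc2)C1)c1cc(OC)c(OC(=O)C(C)(C)C)c(OC)c1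
F7 | step 7 | (4R)-4-[(S)-(3,5-dimethoxy-4-pivaloyloxyphenyl)(methoxymethoxy)methyl]-2-(phenylsulfinyl)tetrahydrofuran | COCO[C@@H]([C@H]1COC(S(=O)c2ccccc2)C1)c1cc(OC)c(OC(=O)C(C)(C)C)c(OC)c1
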